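## Retrosynthetic overview

1. Target 27 ⇐ hydroxyl-directed reduction of the oxolan-3-one 26 (sets the C3 carbinol) ⇐ desilylation of 25.
2. 25 ⇐ acyclic α-diazo ketone 22 by Rh(II) oxonium-ylide formation and [1,2]-Stevens shift, which closes the oxolane (O1–C2) and makes the ArCH2–C2 bond in one operation. Enabling feature: in the oxolane ring O1 lies between C5 (benzylic, aryl-bearing) and C2 (arylmethyl-bearing), and C3 is oxygenated. This is a 2-benzyl-oxolan-3-one pattern, so the arylmethyl group can be parked on O1 as a benzyl ether of an open-chain precursor.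
3. 22 ⇐ terminal alkyne 19 (hydration, diazo transfer) ⇐ aldehyde 10 + chiral allenylzinc from mesylate 15 (anti adduct 17), then O-benzylation with imidate 18.
4. 10 ⇐ cis-2,3-dihydrobenzofuran by enantioselective Rh(II) intramolecular C–H insertion of aryl diazoacetate 6 ⇐ 5-iodovanillin 4 + benzyl alcohol 3 (from vanillin 1).
5. Ring order: dihydrofuran ring of the benzofuran first (step 5), oxolane last (step 18); all three arenes are bought.

Key step: step 18

Assumption: the sense of induction of Rh2(S-PTTL)4 in step 5 and of the allenylzinc addition in step 13 is taken from the accepted stereochemical models of these reactions; if either proved opposite, the antipodal catalyst or the mesylate from the (S)-aldehyde would be used.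

Abbreviations used in names: TIPS = triisopropylsilyl; TIPSO = triisopropylsilyloxy; ArCH2 = 3-methoxy-4-(triisopropylsilyloxy)benzyl; DHB = (2R,3R)-7-methoxy-2-[3-methoxy-4-(triisopropylsilyloxy)phenyl]-3-[(triisopropylsilyloxy)methyl]-2,3-dihydro-1-benzofuran-5-yl (the 2,3-cis ring).

## Route

Step 1
Reactants: 1 vanillin
Product: 2 3-methoxy-4-(triisopropylsilyloxy)benzaldehyde
Conditions: TIPSCl (1.2 equiv), imidazole (2.5 equiv), DMF, rt
Reagents that add atoms: triisopropylsilyl chloride CC(C)[Si](Cl)(C(C)C)C(C)C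
Why: Imidazole-promoted silylation of the phenol gives an aryl silyl ether that should survive all later steps and leave with the other silyl groups in step 19.

Step 2
Reactants: 2 3-methoxy-4-(triisopropylsilyloxy)benzaldehyde
Product: 3 [3-methoxy-4-(triisopropylsilyloxy)phenyl]methanol
Conditions: NaBH4, MeOH, 0 °C
Reagents that add atoms: none
Why: Borohydride reduction of the aldehyde to the primary benzylic alcohol.

Step 3
Reactants: 3 [3-methoxy-4-(triisopropylsilyloxy)phenyl]methanol; 4 5-iodovanillin (4-hydroxy-3-iodo-5-methoxybenzaldehyde)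
Product: 5 3-iodo-5-methoxy-4-{[3-methoxy-4-(triisopropylsilyloxy)benzyl]oxy}benzaldehyde
Conditions: PPh3, DIAD, THF, 0 °C → rt
Reagents that add atoms: none
Why: Mitsunobu etherification alkylates the acidic phenol of 4 with the activated primary benzylic alcohol under neutral conditions that spare the aryl silyl ether.

Step 4
Reactants: 5 3-iodo-5-methoxy-4-{[3-methoxy-4-(triisopropylsilyloxy)benzyl]oxy}benzaldehyde
Product: 6 ethyl 2-diazo-2-(5-formyl-3-methoxy-2-{[3-methoxy-4-(triisopropylsilyloxy)benzyl]oxy}phenyl)acetate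
Conditions: ethyl diazoacetate (1.5 equiv), Pd(PPh3)4 (5 mol %), Ag2CO3 (0.5 equiv), Et3N (1.3 equiv), toluene, rt
Reagents that add atoms: ethyl diazoacetate CCOC(=O)C=[N+]=[N-]
Why: Pd-catalysed cross-coupling of the aryl iodide with the C–H bond of the diazo ester (oxidative addition, palladation of the diazo carbon, reductive elimination) installs the aryl diazoacetate with the diazo group intact.

Step 5
Reactants: 6 ethyl 2-diazo-2-(5-formyl-3-methoxy-2-{[3-methoxy-4-(triisopropylsilyloxy)benzyl]oxy}phenyl)acetate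
Product: 7 ethyl (2R,3S)-5-formyl-7-methoxy-2-[3-methoxy-4-(triisopropylsilyloxy)phenyl]-2,3-dihydro-1-benzofuran-3-carboxylate (2,3-cis)
Conditions: Rh2(S-PTTL)4 (1 mol %), toluene, −60 °C, slow addition at high dilution
Reagents that add atoms: none
Why: Enantioselective intramolecular 1,5 C–H insertion of the Rh(II) donor/acceptor carbenoid into the activated O-benzylic C–H bond closes the dihydrofuran ring; the chiral carboxylate catalyst sets both centres, cis by the kinetic preference of this insertion and (2R,3S) as expected for the S-catalyst.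

Step 6
Reactants: 7 ethyl (2R,3S)-5-formyl-7-methoxy-2-[3-methoxy-4-(triisopropylsilyloxy)phenyl]-2,3-dihydro-1-benzofuran-3-carboxylate
Product: 8 [(2R,3R)-5-(hydroxymethyl)-7-methoxy-2-[3-methoxy-4-(triisopropylsilyloxy)phenyl]-2,3-dihydro-1-benzofuran-3-yl]methanol
Conditions: DIBAL-H (5 equiv), CH2Cl2, −78 → −20 °C; Rochelle salt work-up
Reagents that add atoms: none
Why: Non-basic hydride reduction of ester and aldehyde removes the epimerisable ester α-proton before the cis ring can equilibrate to trans.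

Step 7
Reactants: 8 [(2R,3R)-5-(hydroxymethyl)-7-methoxy-2-[3-methoxy-4-(triisopropylsilyloxy)phenyl]-2,3-dihydro-1-benzofuran-3-yl]methanol
Product: 9 (2R,3R)-3-(hydroxymethyl)-7-methoxy-2-[3-methoxy-4-(triisopropylsilyloxy)phenyl]-2,3-dihydro-1-benzofuran-5-carbaldehyde
Conditions: activated MnO2 (excess), CH2Cl2, rt
Reagents that add atoms: none
Why: Manganese dioxide oxidises the benzylic alcohol selectively and leaves the aliphatic primary alcohol untouched.

Step 8
Reactants: 9 (2R,3R)-3-(hydroxymethyl)-7-methoxy-2-[3-methoxy-4-(triisopropylsilyloxy)phenyl]-2,3-dihydro-1-benzofuran-5-carbaldehyde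
Product: 10 (2R,3R)-7-methoxy-2-[3-methoxy-4-(triisopropylsilyloxy)phenyl]-3-[(triisopropylsilyloxy)methyl]-2,3-dihydro-1-benzofuran-5-carbaldehyde (DHB–CHO)
Conditions: TIPSCl, imidazole, DMAP (cat.), DMF, rt
Reagents that add atoms: triisopropylsilyl chloride CC(C)[Si](Cl)(C(C)C)C(C)C
Why: Silylation of the primary alcohol protects it from the organozinc, the benzylating agent and the carbenoid of later steps.

Step 9
Reactants: 11 (R)-2,2-dimethyl-1,3-dioxolane-4-carbaldehyde
Product: 12 (S)-4-ethynyl-2,2-dimethyl-1,3-dioxolane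
Conditions: dimethyl (1-diazo-2-oxopropyl)phosphonate, K2CO3, MeOH, 0 °C → rt
Reagents that add atoms: dimethyl (1-diazo-2-oxopropyl)phosphonate COP(=O)(OC)C(=[N+]=[N-])C(C)=O
Why: Seyferth–Gilbert homologation under the mild carbonate/methanol variant converts the aldehyde into the terminal alkyne without touching the adjacent stereocentre (the descriptor changes from R to S only through the priority rules).

Step 10
Reactants: 12 (S)-4-ethynyl-2,2-dimethyl-1,3-dioxolane
Product: 13 (S)-but-3-yne-1,2-diol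
Conditions: Dowex 50W (H+ form), MeOH/H2O, rt
Reagents that add atoms: none
Why: Acid-catalysed hydrolysis of the acetonide.

Step 11
Reactants: 13 (S)-but-3-yne-1,2-diol
Product: 14 (S)-1-(triisopropylsilyloxy)but-3-yn-2-ol
Conditions: TIPSCl (1.05 equiv), imidazole, CH2Cl2, −20 → 0 °C
Reagents that add atoms: triisopropylsilyl chloride CC(C)[Si](Cl)(C(C)C)C(C)C
Why: The bulky silyl chloride reacts selectively at the primary hydroxyl group.

Step 12
Reactants: 14 (S)-1-(triisopropylsilyloxy)but-3-yn-2-ol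
Product: 15 (S)-1-(triisopropylsilyloxy)but-3-yn-2-yl methanesulfonate
Conditions: MsCl, Et3N, CH2Cl2, −78 → 0 °C
Reagents that add atoms: methanesulfonyl chloride CS(Cl)(=O)=O
Why: Sulfonylation of the propargylic alcohol with retention gives the enantiopure precursor of the chiral allenylmetal.

Step 13
Reactants: 10 DHB–CHO; 15 (S)-1-(triisopropylsilyloxy)but-3-yn-2-yl methanesulfonate
Product: 17 (1S,2R)-1-DHB-2-[(triisopropylsilyloxy)methyl]but-3-yn-1-ol, via allenylzinc reagent 16 (not isolated)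
Conditions: 15 (1.5 equiv), Pd(OAc)2 (5 mol %), PPh3 (5 mol %), Et2Zn (3 equiv), THF, −78 → −20 °C
Reagents that add atoms: diethylzinc CC[Zn]CC (its ethylzinc group is in 16 only)
Why: Anti SN2′ oxidative addition of Pd(0) to the propargylic mesylate, transmetallation to zinc with retention and addition of the (P)-allenylzinc 16 to the aldehyde through a closed SE2′ transition state (chiral propargylic mesylate/Pd/Et2Zn propargylation) should give the anti homopropargylic alcohol; C2 is set by chirality transfer from the mesylate and C1 by the anti preference of the cyclic transition state.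

Step 14
Reactants: 3 [3-methoxy-4-(triisopropylsilyloxy)phenyl]methanol
Product: 18 3-methoxy-4-(triisopropylsilyloxy)benzyl 2,2,2-trichloroacetimidate
Conditions: Cl3CCN, DBU (10 mol %), CH2Cl2, 0 °C
Reagents that add atoms: trichloroacetonitrile ClC(Cl)(Cl)C#N
Why: Base-catalysed addition of the alcohol to trichloroacetonitrile gives the acid-activatable benzyl donor.

Step 15
Reactants: 17 (1S,2R)-1-DHB-2-[(triisopropylsilyloxy)methyl]but-3-yn-1-ol; 18 3-methoxy-4-(triisopropylsilyloxy)benzyl 2,2,2-trichloroacetimidate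
Product: 19 (1S,2R)-1-DHB-1-{[3-methoxy-4-(triisopropylsilyloxy)benzyl]oxy}-2-[(triisopropylsilyloxy)methyl]but-3-yne
Conditions: 18 (2 equiv), La(OTf)3 (5 mol %), toluene, rt
Reagents that add atoms: none
Why: Lewis-acid-catalysed benzylation with the electron-rich trichloroacetimidate works at an acidity too low to ionise the benzylic alcohol and without base (no silyl migration); the C1–O bond of 17 is not broken, so its configuration is kept.

Step 16
Reactants: 19 (1S,2R)-1-DHB-1-{[3-methoxy-4-(triisopropylsilyloxy)benzyl]oxy}-2-[(triisopropylsilyloxy)methyl]but-3-yne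
Product: 20 (3R,4S)-4-DHB-4-{[3-methoxy-4-(triisopropylsilyloxy)benzyl]oxy}-3-[(triisopropylsilyloxy)methyl]butan-2-one
Conditions: Ph3PAuNTf2 (2 mol %), MeOH/H2O (10:1), 40 °C
Reagents that add atoms: water O
Why: Gold(I)-catalysed Markovnikov hydration of the terminal alkyne gives the methyl ketone under near-neutral conditions.

Step 17
Reactants: 20 (3R,4S)-4-DHB-4-{[3-methoxy-4-(triisopropylsilyloxy)benzyl]oxy}-3-[(triisopropylsilyloxy)methyl]butan-2-one
Product: 22 (3R,4S)-1-diazo-4-DHB-4-{[3-methoxy-4-(triisopropylsilyloxy)benzyl]oxy}-3-[(triisopropylsilyloxy)methyl]butan-2-one, via trifluoroacetyl diketone 21 (not isolated)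
Conditions: LiHMDS (1.1 equiv), THF, −78 °C; CF3CO2CH2CF3 (1.2 equiv); aq. NH4Cl work-up; then 4-acetamidobenzenesulfonyl azide (1.5 equiv), Et3N (1.5 equiv), H2O (1 equiv), MeCN, rt
Reagents that add atoms: 4-acetamidobenzenesulfonyl azide CC(=O)Nc1ccc(cc1)S(=O)(=O)N=[N+]=[N-]; 2,2,2-trifluoroethyl trifluoroacetate O=C(OCC(F)(F)F)C(F)(F)F (its trifluoroacetyl group is in 21 only)
Why: Detrifluoroacetylative (Regitz-type) diazo transfer: kinetic enolisation at the methyl group, Claisen condensation to the activated diketone 21 and diazo transfer with loss of the trifluoroacetyl group give the terminal diazo ketone without touching the α-stereocentre.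

Step 18
Reactants: 22 (3R,4S)-1-diazo-4-DHB-4-{[3-methoxy-4-(triisopropylsilyloxy)benzyl]oxy}-3-[(triisopropylsilyloxy)methyl]butan-2-one
Product: 25 (2S,4R,5S)-2-[3-methoxy-4-(triisopropylsilyloxy)benzyl]-5-DHB-4-[(triisopropylsilyloxy)methyl]dihydrofuran-3(2H)-one (2,5-cis; 4,5-trans), via oxonium ylide 23 (not isolated), via C2-epimeric ketone 24 (not isolated)
Conditions: Rh2(OAc)4 (2 mol %), CH2Cl2, rt, slow addition of 22 (final 5 mM); then DBU (0.2 equiv), rt
Reagents that add atoms: none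
Why: Rh(II) converts the diazo ketone into an electrophilic α-oxo carbenoid that is captured by a lone pair of the benzylic ether oxygen to give the five-membered oxonium ylide 23; homolysis of its exocyclic O–CH2Ar bond and in-cage recombination of the arylmethyl radical at the ylide carbon ([1,2]-Stevens shift) form the ArCH2–C2 bond and leave the ether oxygen as ring O1. The closest known reaction type is the Rh(II)- or Cu(II)-catalysed conversion of acyclic benzyloxy diazo ketones into 2-benzyl-dihydrofuran-3(2H)-ones. The oxolanone ring is closed by O1–C2 bond formation, i.e. attack of the ether oxygen on the carbenoid carbon through a five-membered cyclic ylide, and no other ring is formed. C4 and C5 are carried over unchanged from 22, whereas the new centre C2 comes from a radical-pair recombination that is not expected to be face-selective; because C2 is α to the ketone, the DBU treatment should convert the 2-epimer 24 into 25, in which the 2-arylmethyl, 4-silyloxymethyl and 5-aryl groups can all be pseudo-equatorial. The step needs ylide formation at the benzylic ether oxygen rather than at the silyl ether oxygen or carbenoid addition to the C5 aryl ring, and [1,2]- rather than [1,4]-migration: the first is secured by the 1,5-relationship of carbenoid and ether oxygen together with the bulk and low basicity of the OTIPS oxygen, the second by the Rh(II) carboxylate (radical-pair pathway) and the silyloxy rather than alkoxy para substituent of the migrating group. Migration of the ring C5–O bond (ring contraction) is disfavoured because that bond lies in the ring plane, orthogonal to the enolate π-system, whereas the exocyclic O–CH2Ar bond is aligned with it.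

Step 19
Reactants: 25 (2S,4R,5S)-2-[3-methoxy-4-(triisopropylsilyloxy)benzyl]-5-DHB-4-[(triisopropylsilyloxy)methyl]dihydrofuran-3(2H)-one
Product: 26 (2S,4R,5S)-2-(4-hydroxy-3-methoxybenzyl)-5-[(2R,3R)-2-(4-hydroxy-3-methoxyphenyl)-3-(hydroxymethyl)-7-methoxy-2,3-dihydro-1-benzofuran-5-yl]-4-(hydroxymethyl)dihydrofuran-3(2H)-one
Conditions: TBAF (6 equiv), AcOH (6 equiv), THF, 0 °C → rt
Reagents that add atoms: none
Why: Acetic-acid-buffered fluoride removes the two aryl and two alkyl silyl ethers without the basicity that would epimerise C2 or trigger retro-aldol or β-elimination of the β-hydroxy ketone.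

Step 20
Reactants: 26 (2S,4R,5S)-2-(4-hydroxy-3-methoxybenzyl)-5-[(2R,3R)-2-(4-hydroxy-3-methoxyphenyl)-3-(hydroxymethyl)-7-methoxy-2,3-dihydro-1-benzofuran-5-yl]-4-(hydroxymethyl)dihydrofuran-3(2H)-one
Product: 27 (2S,3S,4S,5S)-2-(4-hydroxy-3-methoxybenzyl)-5-[(2R,3R)-2-(4-hydroxy-3-methoxyphenyl)-3-(hydroxymethyl)-7-methoxy-2,3-dihydro-1-benzofuran-5-yl]-4-(hydroxymethyl)oxolan-3-ol (target)
Conditions: Me4NBH(OAc)3 (6 equiv), MeCN/AcOH (1:1), −30 → −20 °C
Reagents that add atoms: none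
Why: Evans–Saksena directed reduction: the C4 hydroxymethyl group binds the acetoxyborohydride and delivers hydride to C3 on its own face, so the new hydroxyl should be anti to CH2OH (3,4-trans) and syn to the 2-arylmethyl group, which lies on the opposite face and does not hinder delivery.

## Compound list

1 | vanillin | COc1cc(C=O)ccc1O | starting material
2 | 3-methoxy-4-(triisopropylsilyloxy)benzaldehyde | COc1cc(C=O)ccc1O[Si](C(C)C)(C(C)C)C(C)C | intermediate
3 | [3-methoxy-4-(triisopropylsilyloxy)phenyl]methanol | COc1cc(CO)ccc1O[Si](C(C)C)(C(C)C)C(C)C | intermediate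
4 | 5-iodovanillin (4-hydroxy-3-iodo-5-methoxybenzaldehyde) | COc1cc(C=O)cc(I)c1O | starting material
5 | 3-iodo-5-methoxy-4-{[3-methoxy-4-(triisopropylsilyloxy)benzyl]oxy}benzaldehyde | COc1cc(C=O)cc(I)c1OCc1ccc(O[Si](C(C)C)(C(C)C)C(C)C)c(OC)c1 | intermediate
6 | ethyl 2-diazo-2-(5-formyl-3-methoxy-2-{[3-methoxy-4-(triisopropylsilyloxy)benzyl]oxy}phenyl)acetate | CCOC(=O)C(=[N+]=[N-])c1cc(C=O)cc(OC)c1OCc1ccc(O[Si](C(C)C)(C(C)C)C(C)C)c(OC)c1 | intermediate
7 | ethyl (2R,3S)-5-formyl-7-methoxy-2-[3-methoxy-4-(triisopropylsilyloxy)phenyl]-2,3-dihydro-1-benzofuran-3-carboxylate (cis) | O=Cc1cc(OC)c2c(c1)[C@H](C(=O)OCC)[C@H](c1ccc(O[Si](C(C)C)(C(C)C)C(C)C)c(OC)c1)O2 | intermediate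
8 | [(2R,3R)-5-(hydroxymethyl)-7-methoxy-2-[3-methoxy-4-(triisopropylsilyloxy)phenyl]-2,3-dihydro-1-benzofuran-3-yl]methanol | OCc1cc(OC)c2c(c1)[C@H](CO)[C@H](c1ccc(O[Si](C(C)C)(C(C)C)C(C)C)c(OC)c1)O2 | intermediate
9 | (2R,3R)-3-(hydroxymethyl)-7-methoxy-2-[3-methoxy-4-(triisopropylsilyloxy)phenyl]-2,3-dihydro-1-benzofuran-5-carbaldehyde | O=Cc1cc(OC)c2c(c1)[C@H](CO)[C@H](c1ccc(O[Si](C(C)C)(C(C)C)C(C)C)c(OC)c1)O2 | intermediate
10 | (2R,3R)-7-methoxy-2-[3-methoxy-4-(triisopropylsilyloxy)phenyl]-3-[(triisopropylsilyloxy)methyl]-2,3-dihydro-1-benzofuran-5-carbaldehyde (DHB–CHO) | O=Cc1cc(OC)c2c(c1)[C@H](CO[Si](C(C)C)(C(C)C)C(C)C)[C@H](c1ccc(O[Si](C(C)C)(C(C)C)C(C)C)c(OC)c1)O2 | intermediate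
11 | (R)-2,2-dimethyl-1,3-dioxolane-4-carbaldehyde | CC1(C)OC[C@H](C=O)O1 | starting material
12 | (S)-4-ethynyl-2,2-dimethyl-1,3-dioxolane | CC1(C)OC[C@H](C#C)O1 | intermediate
13 | (S)-but-3-yne-1,2-diol | OC[C@H](C#C)O | intermediate
14 | (S)-1-(triisopropylsilyloxy)but-3-yn-2-ol | CC(C)[Si](OC[C@H](C#C)O)(C(C)C)C(C)C | intermediate
15 | (S)-1-(triisopropylsilyloxy)but-3-yn-2-yl methanesulfonate | CC(C)[Si](OC[C@H](C#C)OS(C)(=O)=O)(C(C)C)C(C)C | intermediate
16 | ethyl[(P)-4-(triisopropylsilyloxy)buta-1,2-dien-1-yl]zinc (not isolated) | [H]C([Zn]CC)=[C@]=C([H])CO[Si](C(C)C)(C(C)C)C(C)C | intermediate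
17 | (1S,2R)-1-DHB-2-[(triisopropylsilyloxy)methyl]but-3-yn-1-ol | C#C[C@H](CO[Si](C(C)C)(C(C)C)C(C)C)[C@H](O)c1cc(OC)c2c(c1)[C@H](CO[Si](C(C)C)(C(C)C)C(C)C)[C@H](c1ccc(O[Si](C(C)C)(C(C)C)C(C)C)c(OC)c1)O2 | intermediate
18 | 3-methoxy-4-(triisopropylsilyloxy)benzyl 2,2,2-trichloroacetimidate | COc1cc(COC(=N)C(Cl)(Cl)Cl)ccc1O[Si](C(C)C)(C(C)C)C(C)C | intermediate
19 | (1S,2R)-1-DHB-1-{[3-methoxy-4-(triisopropylsilyloxy)benzyl]oxy}-2-[(triisopropylsilyloxy)methyl]but-3-yne | C#C[C@H](CO[Si](C(C)C)(C(C)C)C(C)C)[C@H](OCc1ccc(O[Si](C(C)C)(C(C)C)C(C)C)c(OC)c1)c1cc(OC)c2c(c1)[C@H](CO[Si](C(C)C)(C(C)C)C(C)C)[C@H](c1ccc(O[Si](C(C)C)(C(C)C)C(C)C)c(OC)c1)O2 | intermediate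
20 | (3R,4S)-4-DHB-4-{[3-methoxy-4-(triisopropylsilyloxy)benzyl]oxy}-3-[(triisopropylsilyloxy)methyl]butan-2-one | CC(=O)[C@H](CO[Si](C(C)C)(C(C)C)C(C)C)[C@H](OCc1ccc(O[Si](C(C)C)(C(C)C)C(C)C)c(OC)c1)c1cc(OC)c2c(c1)[C@H](CO[Si](C(C)C)(C(C)C)C(C)C)[C@H](c1ccc(O[Si](C(C)C)(C(C)C)C(C)C)c(OC)c1)O2 | intermediate
21 | (5R,6S)-6-DHB-1,1,1-trifluoro-6-{[3-methoxy-4-(triisopropylsilyloxy)benzyl]oxy}-5-[(triisopropylsilyloxy)methyl]hexane-2,4-dione (not isolated) | O=C(CC(=O)[C@H](CO[Si](C(C)C)(C(C)C)C(C)C)[C@H](OCc1ccc(O[Si](C(C)C)(C(C)C)C(C)C)c(OC)c1)c1cc(OC)c2c(c1)[C@H](CO[Si](C(C)C)(C(C)C)C(C)C)[C@H](c1ccc(O[Si](C(C)C)(C(C)C)C(C)C)c(OC)c1)O2)C(F)(F)F | intermediate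
22 | (3R,4S)-1-diazo-4-DHB-4-{[3-methoxy-4-(triisopropylsilyloxy)benzyl]oxy}-3-[(triisopropylsilyloxy)methyl]butan-2-one | [N-]=[N+]=CC(=O)[C@H](CO[Si](C(C)C)(C(C)C)C(C)C)[C@H](OCc1ccc(O[Si](C(C)C)(C(C)C)C(C)C)c(OC)c1)c1cc(OC)c2c(c1)[C@H](CO[Si](C(C)C)(C(C)C)C(C)C)[C@H](c1ccc(O[Si](C(C)C)(C(C)C)C(C)C)c(OC)c1)O2 | intermediate
23 | (4R,5S)-1-[3-methoxy-4-(triisopropylsilyloxy)benzyl]-5-DHB-3-oxo-4-[(triisopropylsilyloxy)methyl]oxolan-1-ium-2-ide (cyclic oxonium ylide; not isolated) | [CH-]1[O+](Cc2ccc(O[Si](C(C)C)(C(C)C)C(C)C)c(OC)c2)[C@H](c2cc(OC)c3c(c2)[C@H](CO[Si](C(C)C)(C(C)C)C(C)C)[C@H](c2ccc(O[Si](C(C)C)(C(C)C)C(C)C)c(OC)c2)O3)[C@@H](CO[Si](C(C)C)(C(C)C)C(C)C)C1=O | intermediate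
24 | (2R,4R,5S)-2-[3-methoxy-4-(triisopropylsilyloxy)benzyl]-5-DHB-4-[(triisopropylsilyloxy)methyl]dihydrofuran-3(2H)-one (2-epimer; not isolated) | COc1cc(C[C@H]2O[C@H](c3cc(OC)c4c(c3)[C@H](CO[Si](C(C)C)(C(C)C)C(C)C)[C@H](c3ccc(O[Si](C(C)C)(C(C)C)C(C)C)c(OC)c3)O4)[C@@H](CO[Si](C(C)C)(C(C)C)C(C)C)C2=O)ccc1O[Si](C(C)C)(C(C)C)C(C)C | intermediate
25 | (2S,4R,5S)-2-[3-methoxy-4-(triisopropylsilyloxy)benzyl]-5-DHB-4-[(triisopropylsilyloxy)methyl]dihydrofuran-3(2H)-one | COc1cc(C[C@@H]2O[C@H](c3cc(OC)c4c(c3)[C@H](CO[Si](C(C)C)(C(C)C)C(C)C)[C@H](c3ccc(O[Si](C(C)C)(C(C)C)C(C)C)c(OC)c3)O4)[C@@H](CO[Si](C(C)C)(C(C)C)C(C)C)C2=O)ccc1O[Si](C(C)C)(C(C)C)C(C)C | intermediate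
26 | (2S,4R,5S)-2-(4-hydroxy-3-methoxybenzyl)-5-[(2R,3R)-2-(4-hydroxy-3-methoxyphenyl)-3-(hydroxymethyl)-7-methoxy-2,3-dihydro-1-benzofuran-5-yl]-4-(hydroxymethyl)dihydrofuran-3(2H)-one | COc1cc(C[C@@H]2O[C@H](c3cc(OC)c4c(c3)[C@H](CO)[C@H](c3ccc(O)c(OC)c3)O4)[C@@H](CO)C2=O)ccc1O | intermediate
27 | (2S,3S,4S,5S)-2-(4-hydroxy-3-methoxybenzyl)-5-[(2R,3R)-2-(4-hydroxy-3-methoxyphenyl)-3-(hydroxymethyl)-7-methoxy-2,3-dihydro-1-benzofuran-5-yl]-4-(hydroxymethyl)oxolan-3-ol | COc1cc(C[C@@H]2O[C@H](c3cc(OC)c4c(c3)[C@H](CO)[C@H](c3ccc(O)c(OC)c3)O4)[C@@H](CO)[C@@H]2O)ccc1O | target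

## Step count and risks

Total step count: 20. Longest linear sequence: 15 steps (1, 2, 3, 4, 5, 6, 7, 8, 13, 15, 16, 17, 18, 19, 20).

**Step 18 (ylide formation and [1,2]-shift).** The oxonium ylide may be diverted into a [1,4]-shift of the electron-rich arylmethyl group onto the enolate oxygen, and the carbenoid may add to the electron-rich C5 aryl ring instead of forming the ylide. The equilibration at C2 may also stop at an unfavourable epimer ratio. The fallback leaves the route at alcohol 17 and comes back at ketone 25. Gold-catalysed oxidative cyclisation of the homopropargylic alcohol (Ph3PAuNTf2, 8-methylquinoline N-oxide, DCE, rt; α-oxo gold carbene, O–H insertion) should give (4R,5S)-5-DHB-4-[(triisopropylsilyloxy)methyl]dihydrofuran-3(2H)-one F1. Aldol condensation of F1 with aldehyde 2 (pyrrolidine cat., or neutral alumina, CH2Cl2, rt) should give (Z)-2-[3-methoxy-4-(triisopropylsilyloxy)benzylidene]-5-DHB-4-[(triisopropylsilyloxy)methyl]dihydrofuran-3(2H)-one F2, which carries the bond in question as a C=C bond. Conjugate reduction with hexameric triphenylphosphine copper hydride (wet toluene, rt) followed by the same DBU equilibration leads to 25.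

**Step 16 (alkyne hydration).** The homopropargylic ether oxygens may attack the gold-activated alkyne (5-endo closure with transfer of the electron-rich benzyl group), and the β-benzyloxy group may be eliminated from the product ketone under the Lewis-acidic conditions. The fallback leaves at alkyne 19 and comes back at ketone 20. Markovnikov hydrosilylation ([Cp*Ru(MeCN)3]PF6 2 mol %, HSi(OEt)3, CH2Cl2, 0 °C → rt) should give the 1,1-disubstituted vinylsilane (3R,4S)-4-DHB-4-{[3-methoxy-4-(triisopropylsilyloxy)benzyl]oxy}-2-(triethoxysilyl)-3-[(triisopropylsilyloxy)methyl]but-1-ene F3. Fluoride-free Tamao–Fleming oxidation (H2O2, KHCO3, THF/MeOH), chosen to spare the aryl silyl ethers, then gives 20.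

**Step 15 (O-benzylation).** The acid catalyst may ionise the electron-rich benzylic C–O bond of 17 or 19 (loss of configuration at C1, elimination), while etherification of the hindered secondary alcohol is slow. The fallback sets out from alcohols 3 and 17 and comes back at ether 19. Alcohol 3 is converted (CBr4, PPh3, CH2Cl2, 0 °C) into 4-(bromomethyl)-2-methoxy-1-(triisopropylsilyloxy)benzene F4. Williamson etherification of 17 (NaH, THF, 0 °C, then F4 and Bu4NI, kept cold to suppress 1,3-silyl migration) then gives 19 without any acid.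

Further compounds
F1 | step 18 | (4R,5S)-5-DHB-4-[(triisopropylsilyloxy)methyl]dihydrofuran-3(2H)-one | C1O[C@H](c2cc(OC)c3c(c2)[C@H](CO[Si](C(C)C)(C(C)C)C(C)C)[C@H](c2ccc(O[Si](C(C)C)(C(C)C)C(C)C)c(OC)c2)O3)[C@@H](CO[Si](C(C)C)(C(C)C)C(C)C)C1=O
F2 | step 18 | (Z)-2-[3-methoxy-4-(triisopropylsilyloxy)benzylidene]-5-DHB-4-[(triisopropylsilyloxy)methyl]dihydrofuran-3(2H)-one (4R,5S) | COc1cc(/C=C2\O[C@H](c3cc(OC)c4c(c3)[C@H](CO[Si](C(C)C)(C(C)C)C(C)C)[C@H](c3ccc(O[Si](C(C)C)(C(C)C)C(C)C)c(OC)c3)O4)[C@@H](CO[Si](C(C)C)(C(C)C)C(C)C)C2=O)ccc1O[Si](C(C)C)(C(C)C)C(C)C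
F3 | step 16 | (3R,4S)-4-DHB-4-{[3-methoxy-4-(triisopropylsilyloxy)benzyl]oxy}-2-(triethoxysilyl)-3-[(triisopropylsilyloxy)methyl]but-1-ene | C=C([Si](OCC)(OCC)OCC)[C@H](CO[Si](C(C)C)(C(C)C)C(C)C)[C@H](OCc1ccc(O[Si](C(C)C)(C(C)C)C(C)C)c(OC)c1)c1cc(OC)c2c(c1)[C@H](CO[Si](C(C)C)(C(C)C)C(C)C)[C@H](c1ccc(O[Si](C(C)C)(C(C)C)C(C)C)c(OC)c1)O2
F4 | step 15 | 4-(bromomethyl)-2-methoxy-1-(triisopropylsilyloxy)benzene | COc1cc(CBr)ccc1O[Si](C(C)C)(C(C)C)C(C)C
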